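**Plan**
- Numbering used throughout: C1 ring ketone, C4–C5 oxirane (C15 methyl), C6 lactone carbinol, C7 spiro carbon, C8 ester carbinol, C9 CH2, C10 ether carbon (C14 methyl), C11/C12/C13 lactone α-carbon, carbonyl and exocyclic CH2.
- Cuts, last to first: C11=C13 (carried as CH2SPh); the O8 acyl bond and the C12–O6 lactone bond (C12 is moved over from O8); C8–C9 together with O–C7; C6–C7. The C1–C6/C9/C10/C14/C15 chain is neryl acetate.
- Enabling feature: the oxolane O–C10–C9–C8–C7 lies between the C1 ketone and the lactone carbons. C9–C10–O can therefore be a 2-acyl-2-methyloxirane (the C1 carbonyl forces opening at CH2 and allows two-point activation). C7=C8 can be the enol-ether bond of a 2-silyloxyfuran made of C12, C11, C7, C8 and O8, a temporary 12,8-butenolide ring.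
- Forward: the chain is oxidised on neryl acetate, a Nozaki–Hiyama–Kishi coupling with a tetronic acid triflate joins C6–C7, then one operation closes the ten-membered carbocycle and the oxolane. Lactone transposition to O6 with methacrylation of O8 and sulfoxide elimination finish the route.
- Stereochemistry: C10 from Shi epoxidation followed by hydroxyl-directed epoxidation; C4/C5 from Sharpless epoxidation; C6 from Felkin–Anh addition beside the oxirane; C7 and C8 from C10 through the cis-bridged oxolane formed in the key step.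

Key step: step 15

Remark: C11 in 21–26 is not controlled and is written without configuration, since it becomes trigonal in the last step; the L-fructose-derived Shi ketone is taken as a purchasable catalyst.

**Step 1**
Reactants: 1 neryl acetate
Product: 2 (2Z)-5-[(2S)-3,3-dimethyloxiran-2-yl]-3-methylpent-2-en-1-yl acetate
Conditions: L-fructose-derived Shi ketone (0.3 equiv), KHSO5 (Oxone), K2CO3, Bu4NHSO4, MeCN/CH2(OMe)2/aq. Na2B4O7 buffer, pH 10.5, 0 °C
Reagents that add atoms: potassium peroxymonosulfate (active part of Oxone), OOS(=O)(=O)[O-].[K+]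
Why: Shi asymmetric epoxidation by a chiral dioxirane, which should take the electron-rich terminal trisubstituted alkene in preference to the Z-alkene deactivated by the allylic acetate and, with the L-series ketone, should deliver oxygen through the spiro transition state to the face that gives the (S)-oxirane.

**Step 2**
Reactants: 2 (S)-epoxy acetate
Product: 4 (2Z,6S)-6-hydroxy-3,7-dimethylocta-2,7-dien-1-yl acetate, via allyl trimethylsilyl ether 3 (not isolated)
Conditions: TMSOTf, DBU, toluene, −78 → 23 °C; then 1 M HCl, THF, 0 °C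
Reagents that add atoms: none
Why: Noyori-type isomerisation of a trisubstituted oxirane to an allyl silyl ether, in which silylation opens the ring at the tertiary carbon and DBU removes a methyl proton, so the C–O bond at the stereocentre is untouched and the (S) configuration at C1 is kept.

**Step 3**
Reactants: 4 (S)-allylic alcohol
Product: 5 (2Z,6S)-6-hydroxy-3-methyl-6-[(2R)-2-methyloxiran-2-yl]hex-2-en-1-yl acetate
Conditions: VO(acac)2 (cat.), tBuOOH, CH2Cl2, 0 °C
Reagents that add atoms: tert-butyl hydroperoxide, CC(C)(C)OO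
Why: hydroxyl-directed vanadium-catalysed epoxidation, in which allylic 1,2-strain in the vanadate ester places H and not the chain beside the vinylic methyl, so oxygen should enter syn to the hydroxyl in that conformer and give the erythro isomer (C1 S, C10 R), while the remote Z-alkene should react much more slowly.

**Step 4**
Reactants: 5 epoxy alcohol
Product: 6 (2Z,6S)-3-methyl-6-[(2R)-2-methyloxiran-2-yl]-6-(triethylsilyloxy)hex-2-en-1-yl acetate
Conditions: Et3SiCl, imidazole, DMF, 0 °C
Reagents that add atoms: chlorotriethylsilane, CC[Si](Cl)(CC)CC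
Why: standard silylation of the secondary alcohol, giving a C1 protecting group that survives the CrCl2/NiCl2 coupling and is later removable in the presence of a TBS ether.

**Step 5**
Reactants: 6 silyl ether acetate
Product: 7 (2Z,6S)-3-methyl-6-[(2R)-2-methyloxiran-2-yl]-6-(triethylsilyloxy)hex-2-en-1-ol
Conditions: K2CO3 (cat.), MeOH, 0 °C
Reagents that add atoms: none
Why: mild transesterification (methanolysis) of the primary allylic acetate, which should leave the triethylsilyl ether and the 2,2-disubstituted oxirane untouched.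

**Step 6**
Reactants: 7 Z-allylic alcohol
Product: 8 [(2S,3R)-3-methyl-3-{(3S)-3-[(2R)-2-methyloxiran-2-yl]-3-(triethylsilyloxy)propyl}oxiran-2-yl]methanol
Conditions: Ti(OiPr)4, diethyl L-(+)-tartrate, tBuOOH, 4 Å molecular sieves, CH2Cl2, −20 °C
Reagents that add atoms: tert-butyl hydroperoxide, CC(C)(C)OO
Why: Sharpless asymmetric epoxidation of the nerol-type Z-allylic alcohol, in which the L-(+)-tartrate ligand controls the face and should give the cis-oxirane with C5 S and C4 R, as known for nerol itself.

**Step 7**
Reactants: 8 diepoxy alcohol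
Product: 9 (2R,3R)-3-methyl-3-{(3S)-3-[(2R)-2-methyloxiran-2-yl]-3-(triethylsilyloxy)propyl}oxirane-2-carbaldehyde (same spatial arrangement as 8)
Conditions: Dess–Martin periodinane, NaHCO3, CH2Cl2, 0 → 23 °C
Reagents that add atoms: none
Why: buffered Dess–Martin oxidation of a 2,3-epoxy alcohol to the cis-epoxy aldehyde, which is used crude to avoid epimerisation at C5.

**Step 8**
Reactants: 10 tetronic acid; 11 formaldehyde; 12 thiophenol
Product: 13 4-hydroxy-3-[(phenylsulfanyl)methyl]furan-2(5H)-one
Conditions: aq. HCHO (37 %), PhSH, Et3N (cat.), EtOH, 23 °C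
Reagents that add atoms: none
Why: Knoevenagel condensation of the cyclic 1,3-dicarbonyl compound with formaldehyde and thia-Michael trapping of the 3-methylene intermediate by thiophenol, which installs C13 in a masked, non-electrophilic form.

**Step 9**
Reactants: 13 thiomethyl tetronic acid
Product: 14 5-oxo-4-[(phenylsulfanyl)methyl]-2,5-dihydrofuran-3-yl trifluoromethanesulfonate
Conditions: Tf2O, iPr2NEt, CH2Cl2, −78 °C
Reagents that add atoms: trifluoromethanesulfonic anhydride, O=S(=O)(OS(=O)(=O)C(F)(F)F)C(F)(F)F
Why: O-triflation of the tetronic acid enol, which gives the β-acyl vinyl triflate needed for the CrCl2/NiCl2 coupling.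

**Step 10**
Reactants: 9 epoxy aldehyde; 14 butenolide triflate
Product: 15 3-[(phenylsulfanyl)methyl]furan-2(5H)-one carrying at ring C4 (= C7) the chain C6H(OH)–C5/C4 cis-oxirane (C4 methyl)–C3H2–C2H2–C1H(OSiEt3)–C10/C9 oxirane (C10 methyl); 1S,4R,5S,6S,10R
Conditions: CrCl2 (4 equiv), NiCl2 (2 mol %), DMF/THF, 23 °C
Reagents that add atoms: none
Why: Nozaki–Hiyama–Kishi coupling, in which the alkenylchromium reagent formed from the triflate adds only to the aldehyde and Felkin–Anh attack anti to the oxirane C–O bond of the cis-epoxy aldehyde should give the anti (erythro) epoxy alcohol, C6 S as drawn.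

**Step 11**
Reactants: 15 butenolide alcohol
Product: 16 the 6-O-tert-butyldimethylsilyl ether of 15 (1S,4R,5S,6S,10R)
Conditions: TBSOTf, 2,6-lutidine, CH2Cl2, −78 °C
Reagents that add atoms: tert-butyldimethylsilyl trifluoromethanesulfonate, CC(C)(C)[Si](C)(C)OS(=O)(=O)C(F)(F)F
Why: silylation of the hindered secondary alcohol with a silyl triflate and a hindered base, which also blocks migration of the lactone acyl group to O6.

**Step 12**
Reactants: 16 bis-silyl ether
Product: 17 the 1-hydroxy compound (16 without the SiEt3 group; 1S,4R,5S,6S,10R)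
Conditions: HF·pyridine, pyridine, THF, 0 °C
Reagents that add atoms: none
Why: selective cleavage of the more labile triethylsilyl ether in the presence of the secondary TBS ether, under buffered conditions known to spare epoxides.

**Step 13**
Reactants: 17 epoxy alcohol
Product: 18 the C1 ketone: butenolide with chain C6H(OTBS)–C5/C4 oxirane–C3H2–C2H2–C1(=O)–C10/C9 oxirane; 4R,5S,6S,10R
Conditions: Dess–Martin periodinane, NaHCO3, CH2Cl2, 0 → 23 °C
Reagents that add atoms: none
Why: Dess–Martin oxidation of the secondary alcohol to the 2-acyl-2-methyloxirane, whose stereocentre C10 is quaternary and cannot epimerise.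

**Step 14**
Reactants: 18 butenolide epoxy ketone
Product: 19 the 2-(triisopropylsilyloxy)furan of 18 (furan C5–H is C8, C3 carries CH2SPh, C4 carries the chain; 4R,5S,6S,10R)
Conditions: iPr3SiOTf (1.05 equiv), Et3N, CH2Cl2, −78 → −20 °C
Reagents that add atoms: triisopropylsilyl trifluoromethanesulfonate, CC(C)[Si](OS(=O)(=O)C(F)(F)F)(C(C)C)C(C)C
Why: soft enolisation of the butenolide to the aromatic 2-silyloxyfuran by O-silylation and loss of the acidic γ-proton at C8, where one equivalent of the bulky silyl triflate at low temperature should leave the much less acidic ketone untouched.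

**Step 15**
Reactants: 19 silyloxyfuran epoxy ketone
Product: 21 7,10-epoxy-bridged tricyclic 12,8-lactone (ten-membered ketone with the oxolane cis-fused at C7–C8 to the lactone; C11 bearing H and CH2SPh; C6 bearing OTBS; 4R,5S,6R,7S,8S,10R), via macrocyclic hydroxy butenolide 20 (not isolated)
Conditions: Sc(OTf)3 (0.5 equiv), CH2Cl2, 19 added over 10 h to 0.001 M, −40 → −10 °C; then DBU (3 equiv), −10 → 23 °C; aq. NH4Cl
Reagents that add atoms: none
Why: Proposed new method: Sc(OTf)3 binds the ketone and oxirane oxygens of the 2-acyl-2-methyloxirane in a five-membered chelate, C8 (C5 of the silyloxyfuran) opens the oxirane at C9 by SN2 (10-endo-tet closure of the carbocycle) to give butenolide 20 with an alkoxide on C10, and this alkoxide, with DBU completing the step, adds to C7, the β-carbon of the regenerated butenolide (5-exo-trig oxa-Michael closure of the oxolane), so the furan C7=C8 bond serves as the two-carbon partner of a formal [3+2] annulation with the C9–C10–O unit. The closest known reactions are the Lewis-acid-mediated opening of terminal epoxides by silyl enol ethers and ketene acetals, the γ-selective vinylogous Mukaiyama reactions of 2-silyloxyfurans, and the base-induced oxa-Michael cyclisation of hydroxyalkyl butenolides to cis-fused furofuranones; their union in one ring-forming operation is the new element. C10, whose configuration comes from steps 1 and 3, controls both new centres, because the C1–C6 chain can span C10 and C7 only as a cis-2,5-bridge of the oxolane, which places C6 anti and the lactone atoms C11 and O8 syn on the ring fusion (7S, 8S), and a C8 epimer that cannot close is returned through the furanolate by DBU. The selectivities needed are γ- over α-attack of the dienol ether (secured by the neutral silyloxyfuran under Lewis acid), C9 over C10 opening (C10 is quaternary and its cation is destabilised by the C1 carbonyl, which also disfavours Meinwald and semipinacol paths), activation of the keto-oxirane over the C4–C5 oxirane (two-point binding, the C6 silyl ether being a poor donor), alkylation over reversible addition to the C1 ketone (that path needs a strained eight-membered ring), and ring closure over oligomerisation (slow addition at high dilution). Thiolate on C13 may leave and re-add by E1cB/thia-Michael exchange without loss, and C11 is left uncontrolled because it becomes trigonal at the end.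

**Step 16**
Reactants: 21 tricyclic 12,8-lactone
Product: 22 hydroxy Weinreb amide: C12 as N-methoxy-N-methylamide on C11, free 8-OH, 6-OTBS, oxolane and macrocycle as in 21; 4R,5S,6R,7S,8S,10R
Conditions: MeNH(OMe)·HCl, iPrMgCl, THF, −20 → 0 °C; aq. NH4Cl; used crude
Reagents that add atoms: N,O-dimethylhydroxylamine hydrochloride, Cl.CNOC
Why: lactone aminolysis with the chloromagnesium amide MeN(OMe)MgCl (Weinreb amide formation), which should open the cis-fused lactone and free the C8 hydroxyl, any enolate or hemiaminal formed at the C1 ketone reverting on work-up.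

**Step 17**
Reactants: 22 hydroxy Weinreb amide
Product: 23 the 8-O-methacrylate of 22
Conditions: methacrylic anhydride, DMAP, Et3N, CH2Cl2, 0 → 23 °C
Reagents that add atoms: methacrylic anhydride, CC(=C)C(=O)OC(=O)C(C)=C
Why: DMAP-catalysed acylation of the secondary C8 alcohol, run at once on crude 22 under non-acidic conditions so that relactonisation of the γ-hydroxy amide should not compete.

**Step 18**
Reactants: 23 methacrylate Weinreb amide
Product: 25 12,6-lactone 8-methacrylate with C11 bearing H and CH2SPh (the 13-phenylthio-11,13-dihydro form of the target; 4R,5S,6R,7S,8S,10R), via hydroxy Weinreb amide 24 (not isolated)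
Conditions: HF·pyridine, pyridine, THF, 0 → 23 °C; then PPTS, CH2Cl2, 23 °C
Reagents that add atoms: none
Why: fluoride cleavage of the TBS ether followed by acid-catalysed lactonisation of the γ-hydroxy Weinreb amide, in which only O6 can attack C12 because O8 is acylated, and the five-membered closure onto the activated amide should outrun 1,3-acyl migration of the methacrylate.

**Step 19**
Reactants: 25 phenylthiomethyl lactone
Product: 27 CNP0241021.1, via sulfoxide 26 (not isolated)
Conditions: mCPBA (1.0 equiv), NaHCO3, CH2Cl2, −78 °C; then toluene, CaCO3, 100 °C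
Reagents that add atoms: none
Why: chemoselective sulfide oxidation and thermal syn-elimination of the sulfoxide (the classical unmasking of an α-methylene lactone), where the only β-hydrogen is on C11, so the C11=C13 bond must form, and the electron-poor methacrylate and the ketone should not react with one equivalent of peracid at −78 °C.

**Compound list**
1 | neryl acetate, (2Z)-3,7-dimethylocta-2,6-dien-1-yl acetate | CC(=O)OC/C=C(/C)CCC=C(C)C | starting material
2 | (2Z)-5-[(2S)-3,3-dimethyloxiran-2-yl]-3-methylpent-2-en-1-yl acetate | CC(=O)OC/C=C(/C)CC[C@@H]1OC1(C)C | intermediate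
3 | (2Z,6S)-3,7-dimethyl-6-(trimethylsilyloxy)octa-2,7-dien-1-yl acetate | CC(=O)OC/C=C(/C)CC[C@H](O[Si](C)(C)C)C(C)=C | intermediate (not isolated)
4 | (2Z,6S)-6-hydroxy-3,7-dimethylocta-2,7-dien-1-yl acetate | CC(=O)OC/C=C(/C)CC[C@H](O)C(C)=C | intermediate
5 | (2Z,6S)-6-hydroxy-3-methyl-6-[(2R)-2-methyloxiran-2-yl]hex-2-en-1-yl acetate | CC(=O)OC/C=C(/C)CC[C@H](O)[C@@]1(C)CO1 | intermediate
6 | (2Z,6S)-3-methyl-6-[(2R)-2-methyloxiran-2-yl]-6-(triethylsilyloxy)hex-2-en-1-yl acetate | CC(=O)OC/C=C(/C)CC[C@H](O[Si](CC)(CC)CC)[C@@]1(C)CO1 | intermediate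
7 | (2Z,6S)-3-methyl-6-[(2R)-2-methyloxiran-2-yl]-6-(triethylsilyloxy)hex-2-en-1-ol | OC/C=C(/C)CC[C@H](O[Si](CC)(CC)CC)[C@@]1(C)CO1 | intermediate
8 | [(2S,3R)-3-methyl-3-{(3S)-3-[(2R)-2-methyloxiran-2-yl]-3-(triethylsilyloxy)propyl}oxiran-2-yl]methanol | OC[C@@H]1O[C@]1(C)CC[C@H](O[Si](CC)(CC)CC)[C@@]2(C)CO2 | intermediate
9 | (2R,3R)-3-methyl-3-{(3S)-3-[(2R)-2-methyloxiran-2-yl]-3-(triethylsilyloxy)propyl}oxirane-2-carbaldehyde | O=C[C@@H]1O[C@]1(C)CC[C@H](O[Si](CC)(CC)CC)[C@@]2(C)CO2 | intermediate
10 | tetronic acid, 4-hydroxyfuran-2(5H)-one | O=C1OCC(O)=C1 | starting material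
11 | formaldehyde | C=O | starting material
12 | thiophenol | Sc1ccccc1 | starting material
13 | 4-hydroxy-3-[(phenylsulfanyl)methyl]furan-2(5H)-one | O=C1OCC(O)=C1CSc1ccccc1 | intermediate
14 | 5-oxo-4-[(phenylsulfanyl)methyl]-2,5-dihydrofuran-3-yl trifluoromethanesulfonate | O=C1OCC(OS(=O)(=O)C(F)(F)F)=C1CSc1ccccc1 | intermediate
15 | butenolide alcohol: 3-(phenylthiomethyl)furan-2(5H)-one with the C6(OH)–C1(OSiEt3) diepoxy chain on ring C4; 1S,4R,5S,6S,10R | O=C1OCC([C@H](O)[C@@H]2O[C@]2(C)CC[C@H](O[Si](CC)(CC)CC)[C@@]3(C)CO3)=C1CSc1ccccc1 | intermediate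
16 | 6-O-TBS ether of 15; 1S,4R,5S,6S,10R | O=C1OCC([C@H](O[Si](C)(C)C(C)(C)C)[C@@H]2O[C@]2(C)CC[C@H](O[Si](CC)(CC)CC)[C@@]3(C)CO3)=C1CSc1ccccc1 | intermediate
17 | 1-hydroxy-6-O-TBS butenolide; 1S,4R,5S,6S,10R | O=C1OCC([C@H](O[Si](C)(C)C(C)(C)C)[C@@H]2O[C@]2(C)CC[C@H](O)[C@@]3(C)CO3)=C1CSc1ccccc1 | intermediate
18 | butenolide epoxy ketone (C1 ketone next to the C10/C9 oxirane); 4R,5S,6S,10R | O=C1OCC([C@H](O[Si](C)(C)C(C)(C)C)[C@@H]2O[C@]2(C)CCC(=O)[C@@]3(C)CO3)=C1CSc1ccccc1 | intermediate
19 | 2-(triisopropylsilyloxy)furan of 18; 4R,5S,6S,10R | CC(C)[Si](Oc1occ([C@H](O[Si](C)(C)C(C)(C)C)[C@@H]2O[C@]2(C)CCC(=O)[C@@]3(C)CO3)c1CSc1ccccc1)(C(C)C)C(C)C | intermediate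
20 | ten-membered carbocycle fused to the 12,8-butenolide (C7=C11), new C8–C9 bond, free C10 hydroxyl; 4R,5S,6S,8S,10R | O=C1O[C@H]2C[C@@](C)(O)C(=O)CC[C@@]3(C)O[C@H]3[C@@H](O[Si](C)(C)C(C)(C)C)C2=C1CSc1ccccc1 | intermediate (not isolated)
21 | 7,10-epoxy-bridged ten-membered ketone with the oxolane cis-fused to the 12,8-lactone, C11 H/CH2SPh, 6-OTBS; 4R,5S,6R,7S,8S,10R | O=C1O[C@H]2C[C@@]3(C)O[C@]2(C1CSc1ccccc1)[C@H](O[Si](C)(C)C(C)(C)C)[C@@H]4O[C@]4(C)CCC3=O | intermediate
22 | 8-hydroxy N-methoxy-N-methylamide (lactone of 21 opened); 4R,5S,6R,7S,8S,10R | O[C@H]1C[C@@]2(C)O[C@]1(C(CSc1ccccc1)C(=O)N(C)OC)[C@H](O[Si](C)(C)C(C)(C)C)[C@@H]3O[C@]3(C)CCC2=O | intermediate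
23 | 8-O-methacrylate of 22 | C=C(C)C(=O)O[C@H]1C[C@@]2(C)O[C@]1(C(CSc1ccccc1)C(=O)N(C)OC)[C@H](O[Si](C)(C)C(C)(C)C)[C@@H]3O[C@]3(C)CCC2=O | intermediate
24 | 6-hydroxy 8-O-methacrylate Weinreb amide (23 without TBS) | C=C(C)C(=O)O[C@H]1C[C@@]2(C)O[C@]1(C(CSc1ccccc1)C(=O)N(C)OC)[C@H](O)[C@@H]3O[C@]3(C)CCC2=O | intermediate (not isolated)
25 | 13-phenylthio-11,13-dihydro form of the target (12,6-lactone, 8-methacrylate); 4R,5S,6R,7S,8S,10R | C=C(C)C(=O)O[C@H]1C[C@@]2(C)O[C@@]13C(CSc4ccccc4)C(=O)O[C@@H]3[C@@H]1O[C@]1(C)CCC2=O | intermediate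
26 | sulfoxide of 25 | C=C(C)C(=O)O[C@H]1C[C@@]2(C)O[C@@]13C(CS(=O)c4ccccc4)C(=O)O[C@@H]3[C@@H]1O[C@]1(C)CCC2=O | intermediate (not isolated)
27 | CNP0241021.1; 4R,5S,6R,7S,8S,10R | C=C(C)C(=O)O[C@H]1C[C@@]2(C)O[C@@]13C(=C)C(=O)O[C@@H]3[C@@H]1O[C@]1(C)CCC2=O | target

**Step count and risks**
Total: 19 steps. Longest linear sequence: 17 steps (steps 1–7 and 10–19); steps 8–9 form the second branch.

Step 15 (proposed new method). The ten-membered closure may be too slow, so that protodesilylation, oligomerisation, addition to the activated C1 ketone or Lewis-acid opening of the C4–C5 oxirane take over. The fallback sets out from 19 and returns at 21; it makes C8 a sulfur-stabilised carbanion, the known way to close carbocycles by intramolecular epoxide opening. PhSCl (CH2Cl2, −78 °C) sulfenylates the silyloxyfuran at C8 to give the 8-phenylthio butenolide F1. LiN(SiMe3)2 with LiClO4 in THF at 0.001 M should form the thio-stabilised furanolate, which opens the oxirane at C9; the alkoxide then adds to C7 to give the 8-phenylthio tricyclic lactone F2. Bu3SnH/AIBN (benzene, 80 °C) cleaves the C8–S bond of this O,S-acetal through the α-oxy radical, which can only take hydrogen to give the cis-fused lactone 21; the primary C13 sulfide should survive.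

Step 16. Ring opening of the hindered lactone by the chloromagnesium amide may be incomplete, thiolate may be lost by β-elimination, or the hydroxy amide may relactonise before acylation. The fallback sets out from 21 and returns at 25; it uses acyl transfer instead of aminolysis. HF·pyridine frees the C6 hydroxyl to give the 6-hydroxy 12,8-lactone F3. Catalytic DBU in toluene at 60 °C equilibrates the lactone from O8 to O6 to give the 8-hydroxy 12,6-lactone F4, which is acylated with methacrylic anhydride/DMAP to 25. This depends on the equilibrium position, which is not known.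

Step 10. Facial selectivity in the addition to the α,β-epoxy aldehyde may be poor. The fallback sets out from 15 (as the C6 epimer mixture) and returns at 15. Dess–Martin oxidation gives the 6-keto butenolide F5, and Zn(BH4)2 in Et2O at −20 °C reduces it under chelation between the ketone and oxirane oxygens, the known route to anti (erythro) epoxy alcohols.

**Further compounds**
F1 | step 15 | 8-phenylthio butenolide (18 with SPh on the lactone CH2 carbon C8) | O=C1OC(Sc2ccccc2)C([C@H](O[Si](C)(C)C(C)(C)C)[C@@H]2O[C@]2(C)CCC(=O)[C@@]3(C)CO3)=C1CSc1ccccc1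
F2 | step 15 | 8-phenylthio analogue of 21 (SPh in place of H8) | O=C1O[C@@]2(Sc3ccccc3)C[C@@]4(C)O[C@]2(C1CSc1ccccc1)[C@H](O[Si](C)(C)C(C)(C)C)[C@@H]5O[C@]5(C)CCC4=O
F3 | step 16 | 6-hydroxy 12,8-lactone (21 without TBS) | O=C1O[C@H]2C[C@@]3(C)O[C@]2(C1CSc1ccccc1)[C@H](O)[C@@H]4O[C@]4(C)CCC3=O
F4 | step 16 | 8-hydroxy 12,6-lactone (25 without the methacryloyl group) | O[C@H]1C[C@@]2(C)O[C@@]13C(CSc4ccccc4)C(=O)O[C@@H]3[C@@H]1O[C@]1(C)CCC2=O
F5 | step 10 | 6-keto butenolide (15 oxidised at C6) | O=C1OCC(C(=O)[C@@H]2O[C@]2(C)CC[C@H](O[Si](CC)(CC)CC)[C@@]3(C)CO3)=C1CSc1ccccc1
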